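**Strategy.** Everything rests on cutting the bond between indole C3 and the ketone carbon of the glyoxylamide, after lowering that carbon to the CH2 of a glycinamide. The complete Boc-protected spermidine arm is first attached to N-(4-methoxyphenyl)glycine. A copper-catalysed double cross-dehydrogenative coupling then joins the glycine α-carbon to the free C3–H of 6-bromoindole and lifts it to the ketone level (ketimine, hydrolysed on work-up) in one operation. The step exploits the enamine-type nucleophilicity of C3 in the pyrrole ring (N1–C2=C3) and the fact that the C(=O)–C(=O)–NH unit is a twice-oxidised glycine amide. Neither partner needs a halide, a metal or N1 protection.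

Key step: step 2

Remark: the target has no stereocentre, axis or configurable double bond, so it is achiral and there is no enantiomer to select; the one stereocentre that arises in the key step is racemic and is erased in the same flask.

PMP = 4-methoxyphenyl. Spermidine numbering: N1 is the aminopropyl end, N4 the inner nitrogen, N8 the aminobutyl end.

Step 1
Reactants: 1 N4,N8-di-Boc-spermidine; 2 N-(4-methoxyphenyl)glycine
Product: 3 N1-[N-(4-methoxyphenyl)glycyl]-N4,N8-di-Boc-spermidine
Conditions: EDC (free base, 1.2 equiv), HOBt (1.2 equiv), CH2Cl2, 0 °C → rt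
Reagents that add atoms: none
Why: In this carbodiimide/HOBt amide coupling the primary alkylamine of 1 is by far the best nucleophile present, so it should take the activated ester of 2 faster than the weakly nucleophilic anilino N–H or the carbamate N–H; no stereocentre is involved.

Step 2
Reactants: 3 N1-[N-(4-methoxyphenyl)glycyl]-N4,N8-di-Boc-spermidine; 4 6-bromo-1H-indole
Product: 8 N4,N8-di-Boc-didemnidine B, via aldimine 5 (not isolated), via amine adduct 6 (not isolated), via ketimine 7 (not isolated)
Conditions: CuBr (10 mol %), t-BuOOH (5.5 M in decane, 3 equiv, slow addition), 3 (1.2 equiv), DCE, rt → 50 °C; then 1 M aq HCl/THF, rt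
Reagents that add atoms: water, O
Why: Cu/t-BuOOH takes two hydrogens from the N-aryl glycine unit of 3 (electron transfer at the electron-rich PMP-nitrogen, then loss of the captodative α-C–H) to give the N,O-chelated, electrophilic α-imino amide 5, and the enamine-type C3 of the pyrrole ring of 4 adds to its C=N carbon in an aza-Friedel–Crafts step that forms the C3–Cα bond of 6. The remaining α-C–H of 6 is flanked by the amine nitrogen, the amide carbonyl and the indol-3-yl group and is therefore weaker than those of 3, so a second dehydrogenation to the fully conjugated ketimine 7 should follow in the same flask, and dilute acid then exchanges =N–PMP for =O. The closest known reaction type is the copper-catalysed cross-dehydrogenative coupling of N-aryl glycine esters and amides with N–H indoles, including its double-oxidation variant that ends at 2-(indol-3-yl)-2-imino- and 2-oxo-carbonyl compounds. No ring is closed, and the only new stereocentre (Cα of 6) is racemic, transient and erased in 7. The step needs C3 over N1/C2 selectivity (secured by the innate enamine reactivity of an unprotected indole in a neutral medium), oxidation of the glycine CH2 rather than of the carbamate- or amide-bound N–CH2 groups or of the indole (secured by the low oxidation potential of the PMP-amine), and survival of C6–Br and both Boc groups (no Pd or Ni, no base, only brief dilute acid). A small excess of 3 over 4 and slow addition of the peroxide should hold back displacement of the arylamine by a second indole and oxidation of free indole.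

Step 3
Reactants: 8 N4,N8-di-Boc-didemnidine B
Product: 10 didemnidine B, via bis-TFA salt 9 (not isolated)
Conditions: TFA/CH2Cl2 (1:4), 0 °C → rt; evaporate; aq Na2CO3 (pH 11), extraction with CHCl3/i-PrOH (3:1)
Reagents that add atoms: none
Why: Acidolytic Boc cleavage (loss of isobutene, then decarboxylation) should free N4 and N8, while the indole ring (deactivated by the glyoxyl group and bromine), the α-ketoamide and the aryl bromide are inert to TFA, and carbonate is mild enough to release the free base without deprotonating the indole N–H.

**Compound list**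

1 | tert-butyl N-(3-aminopropyl)-N-[4-(tert-butoxycarbonylamino)butyl]carbamate (N4,N8-di-Boc-spermidine, catalogue name N1,N5-bis-Boc-spermidine; achiral) | NCCCN(CCCCNC(=O)OC(C)(C)C)C(=O)OC(C)(C)C | starting material
2 | N-(4-methoxyphenyl)glycine | COc1ccc(NCC(=O)O)cc1 | starting material
3 | tert-butyl N-[4-(tert-butoxycarbonylamino)butyl]-N-(3-{2-[(4-methoxyphenyl)amino]acetamido}propyl)carbamate (PMP-glycinamide of 1) | COc1ccc(NCC(=O)NCCCN(CCCCNC(=O)OC(C)(C)C)C(=O)OC(C)(C)C)cc1 | intermediate
4 | 6-bromo-1H-indole | Brc1ccc2cc[nH]c2c1 | starting material
5 | (E)-α-imino amide, PMP–N=CH–C(=O)NH– arm of 3 after the first dehydrogenation | COc1ccc(/N=C/C(=O)NCCCN(CCCCNC(=O)OC(C)(C)C)C(=O)OC(C)(C)C)cc1 | intermediate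
6 | rac-2-(6-bromo-1H-indol-3-yl)-2-[(4-methoxyphenyl)amino]acetamide carrying the di-Boc-spermidine arm on the amide nitrogen | COc1ccc(NC(C(=O)NCCCN(CCCCNC(=O)OC(C)(C)C)C(=O)OC(C)(C)C)c2c[nH]c3cc(Br)ccc23)cc1 | intermediate
7 | 2-(6-bromo-1H-indol-3-yl)-2-[(4-methoxyphenyl)imino]acetamide carrying the di-Boc-spermidine arm (C=N geometry not controlled) | COc1ccc(N=C(C(=O)NCCCN(CCCCNC(=O)OC(C)(C)C)C(=O)OC(C)(C)C)c2c[nH]c3cc(Br)ccc23)cc1 | intermediate
8 | tert-butyl N-{3-[2-(6-bromo-1H-indol-3-yl)-2-oxoacetamido]propyl}-N-[4-(tert-butoxycarbonylamino)butyl]carbamate (N4,N8-di-Boc-didemnidine B) | CC(C)(C)OC(=O)NCCCCN(CCCNC(=O)C(=O)c1c[nH]c2cc(Br)ccc12)C(=O)OC(C)(C)C | intermediate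
9 | didemnidine B bis(trifluoroacetate) | NCCCCNCCCNC(=O)C(=O)c1c[nH]c2cc(Br)ccc12.OC(=O)C(F)(F)F.OC(=O)C(F)(F)F | intermediate
10 | didemnidine B, N-{3-[(4-aminobutyl)amino]propyl}-2-(6-bromo-1H-indol-3-yl)-2-oxoacetamide (achiral) | NCCCCNCCCNC(=O)C(=O)c1c[nH]c2cc(Br)ccc12 | target

Total step count: 3
Longest linear sequence: 3

**Steps most likely to fail**

1. **Step 2.** The cascade may stall at the amine oxidation level, a second indole may displace the arylamine from the first adduct, or the peroxide may attack the C2=C3 bond of unreacted indole. The fallback sets out from 1 and comes back at 8. It makes the same C3–C bond by polar acylation at the full oxidation level.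
   - Amine 1 is acylated with methyl chlorooxoacetate (Et3N, CH2Cl2, 0 °C) to the methyl oxamate F1.
   - Saponification (LiOH, THF/H2O, then KHSO4) gives the oxamic acid F2.
   - 1-Chloro-N,N,2-trimethylpropenylamine (CH2Cl2, 0 °C, neutral conditions that spare Boc) converts it into the oxamoyl chloride F3.
   - F3 is added at −20 to 0 °C to 6-bromoindole 4 pre-complexed with Et2AlCl in CH2Cl2. This Friedel–Crafts C3-acylation of an N–H indole, in which the aluminium alkyl also scavenges the acid, should give 8 directly.

2. **Step 1.** Self-acylation at the anilino nitrogen of 2 (oligomerisation, diketopiperazine formation) may compete with acylation of 1. The fallback sets out from 1 and comes back at 3. It makes the aryl-N–CH2 bond last instead of the amide bond.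
   - 1 is acylated with bromoacetyl bromide under two-phase Schotten–Baumann conditions (CH2Cl2/aq NaHCO3, 0 °C) to the bromoacetamide F4.
   - The bromide is displaced by excess p-anisidine (K2CO3, cat. NaI, MeCN, 50 °C, SN2) to give 3.

3. **Step 3.** Several things may go wrong here:
   - tert-Butyl cations released in strong acid may alkylate the indole.
   - Cleavage of the hindered N4 carbamate may lag.
   - The very polar free base may be lost to the aqueous phase.
   - The free base may undergo N1→N4 acyl shift during the basic work-up.

   The fallback sets out from 8 and comes back at 10. It is a silylative, non-aqueous cleavage.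
   - TMSOTf/2,6-lutidine (CH2Cl2, 0 °C) turns both carbamates into the bis(trimethylsilyl carbamate) F5, with the base taking the proton so that isobutene leaves.
   - Methanol collapses F5 to the amines.
   - Catch-and-release on a sulfonic acid resin (wash MeOH, elute NH3/MeOH) should deliver 10 without an aqueous basic extraction.

**Further compounds**

F1 | step 2 | methyl oxamate of 1, methyl 2-oxo-2-[(3-{Boc[4-(Boc-amino)butyl]amino}propyl)amino]acetate | COC(=O)C(=O)NCCCN(CCCCNC(=O)OC(C)(C)C)C(=O)OC(C)(C)C
F2 | step 2 | oxamic acid of 1 | OC(=O)C(=O)NCCCN(CCCCNC(=O)OC(C)(C)C)C(=O)OC(C)(C)C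
F3 | step 2 | oxamoyl chloride of 1 | ClC(=O)C(=O)NCCCN(CCCCNC(=O)OC(C)(C)C)C(=O)OC(C)(C)C
F4 | step 1 | bromoacetamide of 1 | BrCC(=O)NCCCN(CCCCNC(=O)OC(C)(C)C)C(=O)OC(C)(C)C
F5 | step 3 | N4,N8-bis(trimethylsilyloxycarbonyl)-didemnidine B | C[Si](C)(C)OC(=O)NCCCCN(CCCNC(=O)C(=O)c1c[nH]c2cc(Br)ccc12)C(=O)O[Si](C)(C)C
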